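**Strategy.** The flavone is disconnected at C4–C4a. Ring A is fully substituted, so its phenol precursor carries a single aromatic C–H (the future C4a), flanked by O1 and the C5 methoxy group and para to O7. An acyl cation at C4 can therefore bond at only one place. Activating a 3-aryloxy-2-methoxyacrylic acid that already holds ring B, the C3 methoxy group and the O1–C2 ether link closes the pyranone ring (ring C) in one intramolecular Friedel–Crafts acylation. The precursor is the 7,4'-di-O-benzyl acid 16, assembled from a pentaoxygenated phenol and an enol tosylate by vinylic substitution. Hydrogenolysis then frees both phenols.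

Key step: step 10

Assumption: enol tosylate 14 and ester 15 are drawn as E isomers (sulfonyloxy or aryloxy group cis to the ester), as expected from a chelated enolate; any Z isomer would behave alike, because steps 8 and 10 pass through freely rotating intermediates. Conjugate bases formed by plain deprotonation (enolates, phenoxides, carboxylates) are treated as forms of the numbered compound.

**Step 1**
Reactants: 1 2,6-dimethoxyphenol
Product: 2 2-(benzyloxy)-1,3-dimethoxybenzene
Conditions: BnBr, K2CO3, DMF, 60 °C
Reagents that add atoms: benzyl bromide, BrCc1ccccc1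
Why: Williamson ether synthesis on the acidic phenol masks the future 7-OH as a benzyl ether that is twisted out of plane by its two ortho methoxy groups and so leaves the directing power with those methoxy groups.

**Step 2**
Reactants: 2 2-(benzyloxy)-1,3-dimethoxybenzene
Product: 3 3-(benzyloxy)-1,5-dibromo-2,4-dimethoxybenzene
Conditions: NBS (2.2 equiv), MeCN, rt to 45 °C, dark
Reagents that add atoms: N-bromosuccinimide, O=C1CCC(=O)N1Br
Why: Electrophilic aromatic bromination goes ortho to one methoxy group and para to the other, so both bromines should enter the two equivalent positions and the carbon para to the benzyloxy group stays free.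

**Step 3**
Reactants: 3 3-(benzyloxy)-1,5-dibromo-2,4-dimethoxybenzene
Product: 6 3-(benzyloxy)-5-bromo-2,4-dimethoxyphenol, via aryllithium 4 (not isolated), via lithium aryltrimethoxyborate 5 (not isolated)
Conditions: n-BuLi (1.0 equiv), THF, −78 °C; B(OMe)3, −78 to 0 °C; AcOH, 30% aq H2O2, 0 °C to rt
Reagents that add atoms: hydrogen peroxide, OO
Why: Bromine–lithium exchange with one equivalent of n-BuLi should stop after one bromine, since a second exchange would need a dianion, which desymmetrises 3; borate trapping and peroxide oxidation (1,2-aryl shift from boron to oxygen) then give the phenol while the benzyl ether is untouched at −78 °C.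

**Step 4**
Reactants: 6 3-(benzyloxy)-5-bromo-2,4-dimethoxyphenol
Product: 7 3-(benzyloxy)-1-bromo-2,4,5-trimethoxybenzene
Conditions: MeI, K2CO3, acetone, 50 °C
Reagents that add atoms: iodomethane, CI
Why: Williamson O-methylation of the phenoxide fixes the oxygen that becomes the C5 methoxy group of the flavone.

**Step 5**
Reactants: 7 3-(benzyloxy)-1-bromo-2,4,5-trimethoxybenzene
Product: 10 3-(benzyloxy)-2,4,5-trimethoxyphenol, via aryllithium 8 (not isolated), via lithium aryltrimethoxyborate 9 (not isolated)
Conditions: n-BuLi (1.05 equiv), THF, −78 °C; B(OMe)3, −78 to 0 °C; AcOH, 30% aq H2O2 (1.2 equiv), 0 °C; under argon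
Reagents that add atoms: hydrogen peroxide, OO
Why: The same bromine–lithium exchange, borate trapping and oxidative boron-to-oxygen shift should turn the remaining C–Br bond into the phenolic C–OH, leaving a ring with one C–H.

**Step 6**
Reactants: 11 methyl methoxyacetate; 12 4-(benzyloxy)benzoyl chloride
Product: 13 methyl 3-[4-(benzyloxy)phenyl]-2-methoxy-3-oxopropanoate
Conditions: LiN(i-Pr)2 (2.2 equiv), 11 (2.2 equiv), THF, −78 °C; then 12, −78 to −20 °C; aq NH4Cl
Reagents that add atoms: none
Why: C-acylation of a preformed lithium ester enolate by an acid chloride (crossed Claisen-type condensation) should give the keto ester, the second equivalent of enolate deprotonating the more acidic product and shielding it from further acylation.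

**Step 7**
Reactants: 13 methyl 3-[4-(benzyloxy)phenyl]-2-methoxy-3-oxopropanoate
Product: 14 methyl (E)-3-[4-(benzyloxy)phenyl]-2-methoxy-3-(tosyloxy)acrylate
Conditions: TsCl, TMEDA, LiCl, MeCN, 0 °C to rt
Reagents that add atoms: p-toluenesulfonyl chloride, Cc1ccc(cc1)S(Cl)(=O)=O
Why: O-sulfonylation of the lithium-chelated enolate of the β-keto ester (enol tosylate formation) is expected to place the tosyloxy group cis to the ester, and the amine base avoids α-chlorination by TsCl.

**Step 8**
Reactants: 10 3-(benzyloxy)-2,4,5-trimethoxyphenol; 14 methyl (E)-3-[4-(benzyloxy)phenyl]-2-methoxy-3-(tosyloxy)acrylate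
Product: 15 methyl (E)-3-[3-(benzyloxy)-2,4,5-trimethoxyphenoxy]-3-[4-(benzyloxy)phenyl]-2-methoxyacrylate
Conditions: Cs2CO3, DMF, rt to 50 °C, argon
Reagents that add atoms: none
Why: Nucleophilic vinylic substitution by addition–elimination, in which the phenoxide adds to the β-carbon of the acrylate and the resulting ester enolate expels tosylate, should form the aryl vinyl ether whatever the tosylate geometry.

**Step 9**
Reactants: 15 methyl (E)-3-[3-(benzyloxy)-2,4,5-trimethoxyphenoxy]-3-[4-(benzyloxy)phenyl]-2-methoxyacrylate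
Product: 16 (E)-3-[3-(benzyloxy)-2,4,5-trimethoxyphenoxy]-3-[4-(benzyloxy)phenyl]-2-methoxyacrylic acid
Conditions: LiOH·H2O, THF/MeOH/H2O, rt to 40 °C; then 1 M HCl, 0 °C, pH 3
Reagents that add atoms: lithium hydroxide (hydroxide oxygen), [Li+].[OH-]
Why: Saponification by acyl–oxygen cleavage should give the acid, because the carboxylate once formed deactivates the push–pull alkene towards conjugate attack by hydroxide, and cold, brief acidification avoids decarboxylation.

**Step 10**
Reactants: 16 (E)-3-[3-(benzyloxy)-2,4,5-trimethoxyphenoxy]-3-[4-(benzyloxy)phenyl]-2-methoxyacrylic acid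
Product: 18 7-(benzyloxy)-2-[4-(benzyloxy)phenyl]-3,5,6,8-tetramethoxy-4H-chromen-4-one, via mixed trifluoroacetic anhydride 17 (not isolated)
Conditions: (CF3CO)2O (3 equiv), CH2Cl2, 0 °C to rt
Reagents that add atoms: none
Why: The anhydride converts acid 16 into mixed anhydride 17, an acylium equivalent, whose acyl carbon is attacked by the only unsubstituted carbon of the phenoxy ring (future C4a, activated by the ortho ether oxygen O1, the ortho methoxy and the para benzyloxy group), after which the sigma complex loses its proton and trifluoroacetate departs. The closest known reaction type is the intramolecular Friedel–Crafts acylation of 3-aryloxyacrylic and 3-aryloxycinnamic acids to chromones and flavones. The pyranone ring (ring C) closes in the 6-exo-trig mode at the acyl carbon, the carbonyl oxygen staying outside the ring, and no stereocentre is created. The step needs site selectivity and a productive alkene geometry: the first is structural because ring A offers a single C–H, whereas closure onto ring B to an indenone would have to use a carbon meta to its benzyloxy group; the second is secured because the push–pull alkene should equilibrate its E and Z forms through C2 protonation by the liberated trifluoroacetic acid, so both isomers drain into 18. Working without a metal Lewis acid should keep both benzyl ethers and the peri C5 methoxy group intact.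

**Step 11**
Reactants: 18 7-(benzyloxy)-2-[4-(benzyloxy)phenyl]-3,5,6,8-tetramethoxy-4H-chromen-4-one
Product: 19 7-hydroxy-2-(4-hydroxyphenyl)-3,5,6,8-tetramethoxy-4H-chromen-4-one
Conditions: H2 (1 atm), 10% Pd/C, EtOAc/MeOH, rt
Reagents that add atoms: none
Why: Catalytic hydrogenolysis should cleave both benzyl aryl ethers, while the chromone double bond (a vinylogous ester inside the pyranone) and the four methyl ethers are not reduced under these conditions.

**Compound list**
1 | 2,6-dimethoxyphenol | COc1cccc(OC)c1O | starting material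
2 | 2-(benzyloxy)-1,3-dimethoxybenzene | COc1cccc(OC)c1OCc1ccccc1 | intermediate
3 | 3-(benzyloxy)-1,5-dibromo-2,4-dimethoxybenzene | COc1c(Br)cc(Br)c(OC)c1OCc1ccccc1 | intermediate
4 | [3-(benzyloxy)-5-bromo-2,4-dimethoxyphenyl]lithium | [Li]c1cc(Br)c(OC)c(OCc2ccccc2)c1OC | intermediate (not isolated)
5 | lithium [3-(benzyloxy)-5-bromo-2,4-dimethoxyphenyl]trimethoxyborate | [Li+].CO[B-](OC)(OC)c1cc(Br)c(OC)c(OCc2ccccc2)c1OC | intermediate (not isolated)
6 | 3-(benzyloxy)-5-bromo-2,4-dimethoxyphenol | Oc1cc(Br)c(OC)c(OCc2ccccc2)c1OC | intermediate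
7 | 3-(benzyloxy)-1-bromo-2,4,5-trimethoxybenzene | COc1cc(Br)c(OC)c(OCc2ccccc2)c1OC | intermediate
8 | [3-(benzyloxy)-2,4,5-trimethoxyphenyl]lithium | [Li]c1cc(OC)c(OC)c(OCc2ccccc2)c1OC | intermediate (not isolated)
9 | lithium [3-(benzyloxy)-2,4,5-trimethoxyphenyl]trimethoxyborate | [Li+].CO[B-](OC)(OC)c1cc(OC)c(OC)c(OCc2ccccc2)c1OC | intermediate (not isolated)
10 | 3-(benzyloxy)-2,4,5-trimethoxyphenol | Oc1cc(OC)c(OC)c(OCc2ccccc2)c1OC | intermediate
11 | methyl methoxyacetate | COCC(=O)OC | starting material
12 | 4-(benzyloxy)benzoyl chloride | O=C(Cl)c1ccc(OCc2ccccc2)cc1 | starting material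
13 | methyl 3-[4-(benzyloxy)phenyl]-2-methoxy-3-oxopropanoate (racemic; the C2 centre is lost in step 7) | COC(=O)C(OC)C(=O)c1ccc(OCc2ccccc2)cc1 | intermediate
14 | methyl (E)-3-[4-(benzyloxy)phenyl]-2-methoxy-3-(tosyloxy)acrylate | COC(=O)/C(OC)=C(\OS(=O)(=O)c1ccc(C)cc1)c1ccc(OCc2ccccc2)cc1 | intermediate
15 | methyl (E)-3-[3-(benzyloxy)-2,4,5-trimethoxyphenoxy]-3-[4-(benzyloxy)phenyl]-2-methoxyacrylate | COC(=O)/C(OC)=C(\Oc1cc(OC)c(OC)c(OCc2ccccc2)c1OC)c1ccc(OCc2ccccc2)cc1 | intermediate
16 | (E)-3-[3-(benzyloxy)-2,4,5-trimethoxyphenoxy]-3-[4-(benzyloxy)phenyl]-2-methoxyacrylic acid | OC(=O)/C(OC)=C(\Oc1cc(OC)c(OC)c(OCc2ccccc2)c1OC)c1ccc(OCc2ccccc2)cc1 | intermediate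
17 | mixed anhydride of acid 16 with trifluoroacetic acid (E) | O=C(OC(=O)C(F)(F)F)/C(OC)=C(\Oc1cc(OC)c(OC)c(OCc2ccccc2)c1OC)c1ccc(OCc2ccccc2)cc1 | intermediate (not isolated)
18 | 7-(benzyloxy)-2-[4-(benzyloxy)phenyl]-3,5,6,8-tetramethoxy-4H-chromen-4-one | COc1c(OCc2ccccc2)c(OC)c2oc(-c3ccc(OCc4ccccc4)cc3)c(OC)c(=O)c2c1OC | intermediate
19 | 7-hydroxy-2-(4-hydroxyphenyl)-3,5,6,8-tetramethoxy-4H-chromen-4-one | COc1c(O)c(OC)c2oc(-c3ccc(O)cc3)c(OC)c(=O)c2c1OC | target

**Step count.** Total: 11 steps. Longest linear sequence: 9 steps (steps 1–5 and 8–11).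

**Steps most likely to fail**

Step 8. The phenoxide may attack the sulfonyl sulfur (sulfonyl transfer that returns keto ester 13), or conjugate addition to the tetrasubstituted, donor-substituted acrylate may be too slow. The fallback replaces the sulfonate by a halide and forms the C–O bond by copper catalysis. It sets out from phenol 10. The partner would be built from bought 4-(benzyloxy)benzaldehyde and methyl 2-(dimethoxyphosphoryl)-2-methoxyacetate by Horner–Wadsworth–Emmons olefination (NaH, THF), giving methyl (Z)-3-[4-(benzyloxy)phenyl]-2-methoxyacrylate F1. Bromine addition (Br2, CH2Cl2, −78 °C) would give methyl 3-[4-(benzyloxy)phenyl]-2,3-dibromo-2-methoxypropanoate F2. Elimination of HBr with Et3N in the same flask, the usual bromination–dehydrobromination of an enol ether, would give methyl 3-[4-(benzyloxy)phenyl]-3-bromo-2-methoxyacrylate F3. Ullmann-type coupling of this bromide with 10 (CuI, N,N-dimethylglycine, Cs2CO3, dioxane, 90 °C) comes back to the route at ester 15; any Z isomer formed is carried on, since step 10 converges both.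

Step 10. The mixed anhydride may fail to acylate the crowded ring carbon before acid-driven processes take over: cleavage of the aryl vinyl ether, or loss or migration of a benzyl group. The fallback is the classical Baker–Venkataraman construction, which forms C4–C4a first on the more activated free phenol. It sets out from phenol 10. Friedel–Crafts acylation at its one free position, ortho to the hydroxyl, with methoxyacetyl chloride and BF3·OEt2 would give 1-[4-(benzyloxy)-2-hydroxy-3,5,6-trimethoxyphenyl]-2-methoxyethan-1-one F4. O-Aroylation with acid chloride 12 in pyridine would give 3-(benzyloxy)-2,4,5-trimethoxy-6-(methoxyacetyl)phenyl 4-(benzyloxy)benzoate F5. Base-induced acyl migration (KOH, pyridine, 50 °C) would give 1-[4-(benzyloxy)-2-hydroxy-3,5,6-trimethoxyphenyl]-3-[4-(benzyloxy)phenyl]-2-methoxypropane-1,3-dione F6. Cyclodehydration (NaOAc, AcOH, 100 °C) comes back to the route at flavone 18.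

Step 9. Hydroxide may add to the β-carbon and expel the phenoxide (the reverse of step 8) faster than it hydrolyses the hindered ester, or the free acid may decarboxylate on acidification. The fallback carries a tert-butyl ester that is removed by alkyl–oxygen cleavage under anhydrous acid. It sets out from acid chloride 12. With bought tert-butyl methoxyacetate under the conditions of step 6 it would give tert-butyl 3-[4-(benzyloxy)phenyl]-2-methoxy-3-oxopropanoate F7. Tosylation as in step 7 would give tert-butyl (E)-3-[4-(benzyloxy)phenyl]-2-methoxy-3-(tosyloxy)acrylate F8. Substitution by phenol 10 as in step 8 would give tert-butyl (E)-3-[3-(benzyloxy)-2,4,5-trimethoxyphenoxy]-3-[4-(benzyloxy)phenyl]-2-methoxyacrylate F9. Brief treatment with CF3CO2H in CH2Cl2 at 0 °C comes back to the route at acid 16, which could be cyclised in the same flask.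

**Further compounds**
F1 | step 8 | methyl (Z)-3-[4-(benzyloxy)phenyl]-2-methoxyacrylate | COC(=O)/C(OC)=C/c1ccc(OCc2ccccc2)cc1
F2 | step 8 | methyl 3-[4-(benzyloxy)phenyl]-2,3-dibromo-2-methoxypropanoate (mixture of racemic diastereomers) | COC(=O)C(Br)(OC)C(Br)c1ccc(OCc2ccccc2)cc1
F3 | step 8 | methyl 3-[4-(benzyloxy)phenyl]-3-bromo-2-methoxyacrylate (E/Z mixture) | COC(=O)C(OC)=C(Br)c1ccc(OCc2ccccc2)cc1
F4 | step 10 | 1-[4-(benzyloxy)-2-hydroxy-3,5,6-trimethoxyphenyl]-2-methoxyethan-1-one | COCC(=O)c1c(O)c(OC)c(OCc2ccccc2)c(OC)c1OC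
F5 | step 10 | 3-(benzyloxy)-2,4,5-trimethoxy-6-(methoxyacetyl)phenyl 4-(benzyloxy)benzoate | COCC(=O)c1c(OC(=O)c2ccc(OCc3ccccc3)cc2)c(OC)c(OCc2ccccc2)c(OC)c1OC
F6 | step 10 | 1-[4-(benzyloxy)-2-hydroxy-3,5,6-trimethoxyphenyl]-3-[4-(benzyloxy)phenyl]-2-methoxypropane-1,3-dione (racemic, enolisable) | COC(C(=O)c1ccc(OCc2ccccc2)cc1)C(=O)c1c(O)c(OC)c(OCc2ccccc2)c(OC)c1OC
F7 | step 9 | tert-butyl 3-[4-(benzyloxy)phenyl]-2-methoxy-3-oxopropanoate (racemic) | COC(C(=O)OC(C)(C)C)C(=O)c1ccc(OCc2ccccc2)cc1
F8 | step 9 | tert-butyl (E)-3-[4-(benzyloxy)phenyl]-2-methoxy-3-(tosyloxy)acrylate | CC(C)(C)OC(=O)/C(OC)=C(\OS(=O)(=O)c1ccc(C)cc1)c1ccc(OCc2ccccc2)cc1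
F9 | step 9 | tert-butyl (E)-3-[3-(benzyloxy)-2,4,5-trimethoxyphenoxy]-3-[4-(benzyloxy)phenyl]-2-methoxyacrylate | CC(C)(C)OC(=O)/C(OC)=C(\Oc1cc(OC)c(OC)c(OCc2ccccc2)c1OC)c1ccc(OCc2ccccc2)cc1
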